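The earlier runs and the new flask stem from a simulated flask with constants of no real substance; the scatter is artificial.

The electrophile is the species to watch in this flask.

| flask | electrophile | free base | protonated nucleophile | remark | time |
|---|---|---|---|---|---|
| larch | 0.10 M | 0.050 M | 0.18 M | the very flask that is asked about, followed so far |  |
| flask | 0.10 M | 0.0500 M | 0.180 M |  | 4.0 min |

larch run (percent of the electrophile charged)

| time / s | electrophile / % | target / % |
|---|---|---|
| 10.0 | 71 | 27 |
| 20.0 | 53 | 47 |
| 40.0 | 29 | 72 |
| 80.0 | 10 | 90 |

(standard deviation of a reading: 1.5 percentage points)

1. part of the electrophile that has reacted at 4.0 min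
2. share of the unused nucleophile that is free and not bound as protonated nucleophile, at 4.0 min

- the earlier runs do not show how much of nucleophile is bound; that part of a forecast is a guess

Test the order first. Over the first 20.0 s of the larch readings, the half-life of the electrophile reads 21.8 s. From there to 80.0 s it reads 24.9 s, a little longer. So treat the loss as nearly pseudo-first-order, with a rate that follows c(electrophile) and a partner that acts as if held steady.

Two times then matter. Take the half-life from the last reading, 24.1 s, and set the asked 4.0 min against it. Their ratio is the halving count, 9.97. My reckoning leaves 0.100% of the electrophile, so c is 99.9%. Read that as a little high, since the half-life lengthens. The readings do not show the bound nucleophile, so fr remains a guess.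

The forecast gives 99.7% and 25%, and says of the second, “the data cannot settle it”. The flask gives 99.8% and 13.8%.

    electrophile + nucleophile → acid set free + target (k = 3.69 M⁻¹ s⁻¹)
    nucleophile + acid set free ⇌ protonated nucleophile, settled at all times (K = 3510 M⁻¹)
    acid set free + free base ⇌ salt of the base (K = 5490 M⁻¹, k = 20.6 M⁻¹ s⁻¹)
    2 nucleophile → self-condensation product (k = 1.62 M⁻¹ s⁻¹)
    crystals ⇌ acid set free, rate k5*(cs5 - [acid set free]) while solid is left; crystals form when [acid set free] > cs5 (solubility = 1.70 mM, k = 1.13 s⁻¹)

In the flask, the 0.179% of electrophile left counts 9.13 halvings against the 9.97 reckoned. A neighbour flask, with 0.11 M of protonated nucleophile and all else held, leaves 7.57% of its electrophile at 4.0 min. That is 3.72 halvings, fewer. The asked flask has not come to rest at 4.0 min. At 40.0 min, ten times the asked time, its c stands at 100%, a change of 0.20 percentage points. But by 40.0 min protonated nucleophile falls from 19.1% to 2.84% of its charge, and the self-condensation product climbs from 0.0202 M to 0.0370 M.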